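Assumption: "single enantiomer" is read as the (2S) compound in ≥98% ee, secured by a late kinetic resolution of the racemic flavanone (the 2R half is sacrificed).

## Retrosynthetic overview

1. Target 26 ⇐ MOM ether 25 ⇐ racemic flavanone 24, resolved by asymmetric transfer hydrogenation that leaves the (2S) ketone.
2. Ring C (the pyranone) is closed last, by oxa-Michael addition within 2'-hydroxychalcone 23.
3. 23 ⇐ Claisen–Schmidt aldol condensation of ring A methyl ketone 7 with ring B aldehyde 21; this makes the future C3–C2 bond.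
4. 7 ⇐ 2,4-dihydroxyacetophenone 1, with the prenyl group placed at C3 by aromatic Claisen rearrangement of a 4-O-(1,1-dimethylallyl) ether.
5. 21 ⇐ 4-hydroxybenzaldehyde 8: the dimethyldihydropyran ring on ring B is built first (propargyl ether rearrangement, hydrogenation), then C8 bromination and prenylation through an arylcopper.

## Route

Step 1
Reactants: 1 1-(2,4-dihydroxyphenyl)ethanone; 2 3-chloro-3-methylbut-1-yne
Product: 3 1-[2-hydroxy-4-(2-methylbut-3-yn-2-yloxy)phenyl]ethanone
Conditions: K2CO3, KI (cat.), CuI (cat.), acetone, reflux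
Reagents that add atoms: none
Why: Copper-assisted Williamson-type propargylic O-alkylation; the 2-OH is hydrogen-bonded to the acetyl group, so only the 4-OH is etherified.

Step 2
Reactants: 3 1-[2-hydroxy-4-(2-methylbut-3-yn-2-yloxy)phenyl]ethanone
Product: 4 1-[2-hydroxy-4-(2-methylbut-3-en-2-yloxy)phenyl]ethanone
Conditions: H2 (1 atm), Pd/CaCO3 poisoned with Pb(OAc)2, quinoline, EtOAc, rt
Reagents that add atoms: none
Why: Lindlar-type semihydrogenation stops at the terminal alkene and leaves the aryl ketone and the ether untouched.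

Step 3
Reactants: 4 1-[2-hydroxy-4-(2-methylbut-3-en-2-yloxy)phenyl]ethanone
Product: 6 1-[2,4-dihydroxy-3-(3-methylbut-2-enyl)phenyl]ethanone, via dienone 5 (not isolated)
Conditions: PhNEt2, 130–140 °C, N2
Reagents that add atoms: none
Why: Aromatic Claisen rearrangement ([3,3]) turns the tertiary allyl ether into a linear prenyl group and goes to C3, between the two oxygens, because the chelated o-hydroxyacetyl unit fixes the C3–C4 bond as the reactive enol double bond (as in the known allyl analogue); the dienone then tautomerises.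

Step 4
Reactants: 6 1-[2,4-dihydroxy-3-(3-methylbut-2-enyl)phenyl]ethanone
Product: 7 1-[2-hydroxy-4-(methoxymethoxy)-3-(3-methylbut-2-enyl)phenyl]ethanone
Conditions: MOMCl (1.2 equiv), K2CO3, acetone, 0 °C to rt
Reagents that add atoms: chloromethyl methyl ether (MOMCl), COCCl
Why: Selective O-alkylation (MOM protection) of the free 4-OH, since the chelated 2-OH is far less nucleophilic.

Step 5
Reactants: 8 4-hydroxybenzaldehyde; 2 3-chloro-3-methylbut-1-yne
Product: 9 4-(2-methylbut-3-yn-2-yloxy)benzaldehyde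
Conditions: K2CO3, KI (cat.), CuI (cat.), acetone, reflux
Reagents that add atoms: none
Why: The same copper-assisted Williamson-type propargylic etherification, here on the only phenol present.

Step 6
Reactants: 9 4-(2-methylbut-3-yn-2-yloxy)benzaldehyde
Product: 13 2,2-dimethyl-2H-chromene-6-carbaldehyde, via allenyl dienone 10 (not isolated), via allenylphenol 11 (not isolated), via quinone methide 12 (not isolated)
Conditions: PhNEt2, 190 °C, N2
Reagents that add atoms: none
Why: Aryl propargyl ether Claisen rearrangement, enolisation, 1,5-hydrogen shift and oxa-6π electrocyclisation form the 2,2-dimethylchromene in one thermal cascade.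

Step 7
Reactants: 13 2,2-dimethyl-2H-chromene-6-carbaldehyde
Product: 14 2,2-dimethylchroman-6-carbaldehyde
Conditions: H2 (1 atm), 5% Pd/C, EtOAc, rt, stopped after 1 equiv H2
Reagents that add atoms: none
Why: Catalytic hydrogenation reduces the cis-disubstituted styrenic alkene much faster than the aryl aldehyde under these mild conditions.

Step 8
Reactants: 14 2,2-dimethylchroman-6-carbaldehyde
Product: 15 8-bromo-2,2-dimethylchroman-6-carbaldehyde
Conditions: Br2 (1.05 equiv), NaOAc, AcOH, rt, dark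
Reagents that add atoms: bromine, BrBr
Why: Electrophilic aromatic bromination goes to C8, the only free position that is ortho to the ring oxygen and meta to the formyl group.

Step 9
Reactants: 15 8-bromo-2,2-dimethylchroman-6-carbaldehyde
Product: 16 2-(8-bromo-2,2-dimethylchroman-6-yl)-1,3-dioxolane
Conditions: HOCH2CH2OH, p-TsOH·H2O (cat.), toluene, reflux, Dean–Stark
Reagents that add atoms: ethane-1,2-diol, OCCO
Why: Acetalisation masks the aldehyde so that it survives the organolithium step.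

Step 10
Reactants: 16 2-(8-bromo-2,2-dimethylchroman-6-yl)-1,3-dioxolane; 17 1-bromo-3-methylbut-2-ene (prenyl bromide)
Product: 20 2-[2,2-dimethyl-8-(3-methylbut-2-enyl)chroman-6-yl]-1,3-dioxolane, via aryllithium 18 (not isolated), via arylcopper 19 (not isolated)
Conditions: n-BuLi, THF, −78 °C; CuBr·SMe2 (1.0 equiv), −78 to −40 °C; then 17, −78 °C to rt
Reagents that add atoms: none
Why: Bromine–lithium exchange, transmetalation to the arylcopper and SN2 allylic substitution at the primary carbon of prenyl bromide give the linear prenyl arene.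

Step 11
Reactants: 20 2-[2,2-dimethyl-8-(3-methylbut-2-enyl)chroman-6-yl]-1,3-dioxolane
Product: 21 2,2-dimethyl-8-(3-methylbut-2-enyl)chroman-6-carbaldehyde
Conditions: 1 M aq. HCl, THF, rt
Reagents that add atoms: water, O
Why: Acid-catalysed acetal hydrolysis is fast for an aryl dioxolane, and a prenyl arene without a free phenol is inert to dilute acid at rt.

Step 12
Reactants: 7 1-[2-hydroxy-4-(methoxymethoxy)-3-(3-methylbut-2-enyl)phenyl]ethanone; 21 2,2-dimethyl-8-(3-methylbut-2-enyl)chroman-6-carbaldehyde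
Product: 23 (E)-3-[2,2-dimethyl-8-(3-methylbut-2-enyl)chroman-6-yl]-1-[2-hydroxy-4-(methoxymethoxy)-3-(3-methylbut-2-enyl)phenyl]prop-2-en-1-one, via aldol adduct 22 (not isolated)
Conditions: KOH (50% aq., excess), EtOH, 0 °C to rt, 24–48 h; cold 1 M HCl work-up
Reagents that add atoms: none
Why: Claisen–Schmidt crossed aldol condensation: the enolate of methyl ketone 7 adds to the non-enolisable aldehyde 21 and E1cB dehydration gives the E-chalcone, joining the ring A and ring B fragments.

Step 13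
Reactants: 23 (E)-3-[2,2-dimethyl-8-(3-methylbut-2-enyl)chroman-6-yl]-1-[2-hydroxy-4-(methoxymethoxy)-3-(3-methylbut-2-enyl)phenyl]prop-2-en-1-one
Product: 24 rac-2-[2,2-dimethyl-8-(3-methylbut-2-enyl)chroman-6-yl]-7-(methoxymethoxy)-8-(3-methylbut-2-enyl)chroman-4-one
Conditions: NaOAc (10 equiv), EtOH, reflux, 24–48 h; recovered 23 resubmitted
Reagents that add atoms: none
Why: Base-mediated intramolecular oxa-Michael addition of the 2'-phenoxide closes ring C; C2 is formed without control (racemic) and is resolved in step 14.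

Step 14
Reactants: 24 rac-2-[2,2-dimethyl-8-(3-methylbut-2-enyl)chroman-6-yl]-7-(methoxymethoxy)-8-(3-methylbut-2-enyl)chroman-4-one
Product: 25 (2S)-2-[2,2-dimethyl-8-(3-methylbut-2-enyl)chroman-6-yl]-7-(methoxymethoxy)-8-(3-methylbut-2-enyl)chroman-4-one
Conditions: RuCl[(R,R)-TsDPEN](p-cymene) (1 mol%), HCO2H/Et3N (5:2), EtOAc, rt, to about 53% conversion (chiral HPLC control); SiO2 chromatography
Reagents that add atoms: none
Why: Noyori-type asymmetric transfer hydrogenation as a kinetic resolution: the (R,R) catalyst reduces the matched (2R) ketone quickly to the cis-(2R,4R)-flavan-4-ol, while the mismatched (2S) ketone is left in ≥98% ee and the isolated prenyl alkenes are not touched.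

Step 15
Reactants: 25 (2S)-2-[2,2-dimethyl-8-(3-methylbut-2-enyl)chroman-6-yl]-7-(methoxymethoxy)-8-(3-methylbut-2-enyl)chroman-4-one
Product: 26 (2S)-2-[2,2-dimethyl-8-(3-methylbut-2-enyl)chroman-6-yl]-7-hydroxy-8-(3-methylbut-2-enyl)chroman-4-one
Conditions: 3 M aq. HCl, MeOH, rt (to 40 °C if slow), stopped at full conversion
Reagents that add atoms: none
Why: Acid-catalysed cleavage of the phenolic MOM acetal under conditions mild enough that the 7-OH does not cyclise onto the 8-prenyl group and C2 is not epimerised (no base, no strong acid, no heat).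

## Compound list

1 | 1-(2,4-dihydroxyphenyl)ethanone (2,4-dihydroxyacetophenone) | CC(=O)c1ccc(O)cc1O | starting material
2 | 3-chloro-3-methylbut-1-yne | CC(C)(Cl)C#C | starting material
3 | 1-[2-hydroxy-4-(2-methylbut-3-yn-2-yloxy)phenyl]ethanone | CC(=O)c1ccc(OC(C)(C)C#C)cc1O | intermediate
4 | 1-[2-hydroxy-4-(2-methylbut-3-en-2-yloxy)phenyl]ethanone | CC(=O)c1ccc(OC(C)(C)C=C)cc1O | intermediate
5 | 4-acetyl-3-hydroxy-2-(3-methylbut-2-enyl)cyclohexa-3,5-dien-1-one (racemic Claisen dienone) | CC(=O)C1=C(O)C(CC=C(C)C)C(=O)C=C1 | intermediate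
6 | 1-[2,4-dihydroxy-3-(3-methylbut-2-enyl)phenyl]ethanone | CC(=O)c1ccc(O)c(CC=C(C)C)c1O | intermediate
7 | 1-[2-hydroxy-4-(methoxymethoxy)-3-(3-methylbut-2-enyl)phenyl]ethanone | CC(=O)c1ccc(OCOC)c(CC=C(C)C)c1O | intermediate
8 | 4-hydroxybenzaldehyde | O=Cc1ccc(O)cc1 | starting material
9 | 4-(2-methylbut-3-yn-2-yloxy)benzaldehyde | O=Cc1ccc(OC(C)(C)C#C)cc1 | intermediate
10 | 3-(3-methylbuta-1,2-dienyl)-4-oxocyclohexa-1,5-diene-1-carbaldehyde (racemic allenyl dienone) | O=CC1=CC(C=C=C(C)C)C(=O)C=C1 | intermediate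
11 | 4-hydroxy-3-(3-methylbuta-1,2-dienyl)benzaldehyde | O=Cc1ccc(O)c(C=C=C(C)C)c1 | intermediate
12 | 3-(3-methylbut-2-enylidene)-4-oxocyclohexa-1,5-diene-1-carbaldehyde (o-quinone methide) | O=CC1=CC(=CC=C(C)C)C(=O)C=C1 | intermediate
13 | 2,2-dimethyl-2H-chromene-6-carbaldehyde | CC1(C)C=Cc2cc(C=O)ccc2O1 | intermediate
14 | 2,2-dimethylchroman-6-carbaldehyde | CC1(C)CCc2cc(C=O)ccc2O1 | intermediate
15 | 8-bromo-2,2-dimethylchroman-6-carbaldehyde | CC1(C)CCc2cc(C=O)cc(Br)c2O1 | intermediate
16 | 2-(8-bromo-2,2-dimethylchroman-6-yl)-1,3-dioxolane | CC1(C)CCc2cc(C3OCCO3)cc(Br)c2O1 | intermediate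
17 | 1-bromo-3-methylbut-2-ene (prenyl bromide) | CC(C)=CCBr | starting material
18 | [6-(1,3-dioxolan-2-yl)-2,2-dimethylchroman-8-yl]lithium | [Li]c1cc(C2OCCO2)cc2CCC(C)(C)Oc12 | intermediate
19 | [6-(1,3-dioxolan-2-yl)-2,2-dimethylchroman-8-yl]copper | [Cu]c1cc(C2OCCO2)cc2CCC(C)(C)Oc12 | intermediate
20 | 2-[2,2-dimethyl-8-(3-methylbut-2-enyl)chroman-6-yl]-1,3-dioxolane | CC(C)=CCc1cc(C2OCCO2)cc2CCC(C)(C)Oc12 | intermediate
21 | 2,2-dimethyl-8-(3-methylbut-2-enyl)chroman-6-carbaldehyde | CC(C)=CCc1cc(C=O)cc2CCC(C)(C)Oc12 | intermediate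
22 | 3-[2,2-dimethyl-8-(3-methylbut-2-enyl)chroman-6-yl]-3-hydroxy-1-[2-hydroxy-4-(methoxymethoxy)-3-(3-methylbut-2-enyl)phenyl]propan-1-one (racemic aldol adduct) | CC(C)=CCc1cc(C(O)CC(=O)c2ccc(OCOC)c(CC=C(C)C)c2O)cc2CCC(C)(C)Oc12 | intermediate
23 | (E)-3-[2,2-dimethyl-8-(3-methylbut-2-enyl)chroman-6-yl]-1-[2-hydroxy-4-(methoxymethoxy)-3-(3-methylbut-2-enyl)phenyl]prop-2-en-1-one | CC(C)=CCc1cc(/C=C/C(=O)c2ccc(OCOC)c(CC=C(C)C)c2O)cc2CCC(C)(C)Oc12 | intermediate
24 | rac-2-[2,2-dimethyl-8-(3-methylbut-2-enyl)chroman-6-yl]-7-(methoxymethoxy)-8-(3-methylbut-2-enyl)chroman-4-one | CC(C)=CCc1cc(C2CC(=O)c3ccc(OCOC)c(CC=C(C)C)c3O2)cc2c1OC(C)(C)CC2 | intermediate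
25 | (2S)-2-[2,2-dimethyl-8-(3-methylbut-2-enyl)chroman-6-yl]-7-(methoxymethoxy)-8-(3-methylbut-2-enyl)chroman-4-one | CC(C)=CCc1cc([C@@H]2CC(=O)c3ccc(OCOC)c(CC=C(C)C)c3O2)cc2c1OC(C)(C)CC2 | intermediate
26 | (2S)-2-[2,2-dimethyl-8-(3-methylbut-2-enyl)chroman-6-yl]-7-hydroxy-8-(3-methylbut-2-enyl)chroman-4-one (CNP0272905.1) | CC(C)=CCc1cc([C@@H]2CC(=O)c3ccc(O)c(CC=C(C)C)c3O2)cc2c1OC(C)(C)CC2 | target

## Step count and risks

Total steps: 15 (ring A piece: steps 1–4; ring B piece: steps 5–11; union and endgame: steps 12–15).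
Longest linear sequence: 11 steps (8 → 26, steps 5–11 then 12–15).

Three steps most likely to fail:

**Step 14 (kinetic resolution).** The selectivity factor for this heavily substituted flavanone is not proven, and wrong conversion costs either ee or yield. The fallback sets out from 24 and comes back at 25. Racemic 24 is separated by preparative chromatography on a chiral stationary phase (amylose tris(3,5-dimethylphenylcarbamate), hexane/i-PrOH or CO2/MeOH). This is a physical separation of the enantiomers, not a selective reaction. The fraction with a positive Cotton effect near 330 nm and a negative one near 290 nm is 25. The other fraction holds the antipode (2R)-2-[2,2-dimethyl-8-(3-methylbut-2-enyl)chroman-6-yl]-7-(methoxymethoxy)-8-(3-methylbut-2-enyl)chroman-4-one F1.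

**Step 15 (acidic MOM removal).** The freed 7-OH can add to the 8-prenyl group to give a pyrano ring, and acid can open ring C and erode the ee. The fallback sets out from 6 (with 21) and comes back at 26, using no protecting group and no acid after the stereocentre exists.
- Unprotected 6 and 21 are condensed under forcing Claisen–Schmidt conditions (60% aq. KOH, EtOH, rt, 3–4 d). This passes through the aldol adduct 3-[2,2-dimethyl-8-(3-methylbut-2-enyl)chroman-6-yl]-1-[2,4-dihydroxy-3-(3-methylbut-2-enyl)phenyl]-3-hydroxypropan-1-one F2 (not isolated) and gives (E)-1-[2,4-dihydroxy-3-(3-methylbut-2-enyl)phenyl]-3-[2,2-dimethyl-8-(3-methylbut-2-enyl)chroman-6-yl]prop-2-en-1-one F3.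
- NaOAc in refluxing EtOH cyclises F3 to racemic 2-[2,2-dimethyl-8-(3-methylbut-2-enyl)chroman-6-yl]-7-hydroxy-8-(3-methylbut-2-enyl)chroman-4-one F4.
- The transfer hydrogenation of step 14 (same (R,R) ruthenium catalyst, HCO2H/Et3N, EtOAc) is then run on the free phenol. It leaves 26 and converts the antipode into (2R,4R)-2-[2,2-dimethyl-8-(3-methylbut-2-enyl)chroman-6-yl]-8-(3-methylbut-2-enyl)chromane-4,7-diol F5, which is removed on silica.

**Step 3 (aromatic Claisen rearrangement).** Some C5 isomer may form, and the tertiary allyl ether can fragment to isoprene and 1. The fallback sets out from 1 and comes back at 7, placing the prenyl group by cross-coupling at a halogenated C3.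
- Iodination of 1 (I2, HIO3, aq. EtOH, 35 °C) between the two hydroxyls gives 1-(2,4-dihydroxy-3-iodophenyl)ethanone F6.
- Selective 4-O-protection (MOMCl, K2CO3, acetone) gives 1-[2-hydroxy-3-iodo-4-(methoxymethoxy)phenyl]ethanone F7.
- Stille coupling with tributyl(3-methylbut-2-enyl)stannane (Pd(PPh3)4, DMF, 90 °C) delivers 7 directly.

## Further compounds

F1 | step 14 | (2R)-2-[2,2-dimethyl-8-(3-methylbut-2-enyl)chroman-6-yl]-7-(methoxymethoxy)-8-(3-methylbut-2-enyl)chroman-4-one | CC(C)=CCc1cc([C@H]2CC(=O)c3ccc(OCOC)c(CC=C(C)C)c3O2)cc2c1OC(C)(C)CC2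
F2 | step 15 | 3-[2,2-dimethyl-8-(3-methylbut-2-enyl)chroman-6-yl]-1-[2,4-dihydroxy-3-(3-methylbut-2-enyl)phenyl]-3-hydroxypropan-1-one (racemic) | CC(C)=CCc1cc(C(O)CC(=O)c2ccc(O)c(CC=C(C)C)c2O)cc2CCC(C)(C)Oc12
F3 | step 15 | (E)-1-[2,4-dihydroxy-3-(3-methylbut-2-enyl)phenyl]-3-[2,2-dimethyl-8-(3-methylbut-2-enyl)chroman-6-yl]prop-2-en-1-one | CC(C)=CCc1cc(/C=C/C(=O)c2ccc(O)c(CC=C(C)C)c2O)cc2CCC(C)(C)Oc12
F4 | step 15 | rac-2-[2,2-dimethyl-8-(3-methylbut-2-enyl)chroman-6-yl]-7-hydroxy-8-(3-methylbut-2-enyl)chroman-4-one | CC(C)=CCc1cc(C2CC(=O)c3ccc(O)c(CC=C(C)C)c3O2)cc2c1OC(C)(C)CC2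
F5 | step 15 | (2R,4R)-2-[2,2-dimethyl-8-(3-methylbut-2-enyl)chroman-6-yl]-8-(3-methylbut-2-enyl)chromane-4,7-diol | CC(C)=CCc1cc([C@H]2C[C@@H](O)c3ccc(O)c(CC=C(C)C)c3O2)cc2c1OC(C)(C)CC2
F6 | step 3 | 1-(2,4-dihydroxy-3-iodophenyl)ethanone | CC(=O)c1ccc(O)c(I)c1O
F7 | step 3 | 1-[2-hydroxy-3-iodo-4-(methoxymethoxy)phenyl]ethanone | CC(=O)c1ccc(OCOC)c(I)c1O
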